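## Retrosynthetic overview

1. The C3 stereocentre (α to C4=O and benzylic to ring B, so base-labile) is made last, by Pd-catalysed decarboxylative asymmetric protonation of the C3=C4 allyl enol carbonate 10; the same catalyst frees the 7-OH from its allyl carbonate.
2. Ring C is opened at O1–C8a: an open-chain 2-fluorodeoxybenzoin (6) takes up formaldehyde at C3 (C2–C3 bond) and the new C2 alkoxide displaces fluoride from C8a of ring A (domino aldol/SNAr).
3. Enabling feature: the C4 carbonyl is ortho to C8a on ring A, so C8a–F is an SNAr site that a C2–O⁻ reaches through a six-membered transition state; C3 lies between C4=O and ring B and is acidic enough for carbonate.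
4. 6 comes from Pd-catalysed α-arylation of THP-protected 2'-fluoro-4'-hydroxyacetophenone with bromochromene 3; ring D of 3 is annulated onto 4-bromo-3-methoxyphenol with prenal.
5. Ring order: A and B are bought, D is closed in step 1, C in step 4.

Key step: step 4

Assumption: the t-BuPHOX enantiomer is taken to be the one with which Meldrum's acid protonates the palladium enolate to the (S)-ketone; a trial run shows which one that is.

## Route

Step 1
Reactants: 1 4-bromo-3-methoxyphenol; 2 3-methylbut-2-enal (prenal)
Product: 3 6-bromo-7-methoxy-2,2-dimethyl-2H-chromene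
Conditions: PhB(OH)2 (1.0 equiv, returned on aqueous work-up), AcOH (cat.), toluene, reflux, Dean–Stark
Reagents that add atoms: none
Why: Phenol–enal chromene annulation, in which the aryl borate delivers prenal to the unhindered ortho position C6 (para to OMe) rather than to C2 between OH and OMe, the benzodioxaborin fragments to an ortho-quinone methide, and oxa-6π-electrocyclisation closes ring D.

Step 2
Reactants: 4 1-(2-fluoro-4-hydroxyphenyl)ethan-1-one
Product: 5 1-[2-fluoro-4-(tetrahydro-2H-pyran-2-yloxy)phenyl]ethan-1-one
Conditions: 3,4-dihydro-2H-pyran (1.5 equiv), PPTS (5 mol%), CH2Cl2, rt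
Reagents that add atoms: 3,4-dihydro-2H-pyran, C1=COCCC1
Why: Acid-catalysed THP acetal formation masks O7, which as a phenoxide para to C4=O would switch off the carbonyl as SNAr activator in step 4; the racemic acetal carbon is of no consequence.

Step 3
Reactants: 3 6-bromo-7-methoxy-2,2-dimethyl-2H-chromene; 5 1-[2-fluoro-4-(tetrahydro-2H-pyran-2-yloxy)phenyl]ethan-1-one
Product: 6 1-[2-fluoro-4-(tetrahydro-2H-pyran-2-yloxy)phenyl]-2-(7-methoxy-2,2-dimethyl-2H-chromen-6-yl)ethan-1-one
Conditions: Pd2(dba)3 (1.5 mol%), XPhos (3.6 mol%), K3PO4 (2.3 equiv), toluene, 90 °C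
Reagents that add atoms: none
Why: Palladium-catalysed α-arylation of a methyl ketone enolate (Buchwald–Hartwig-type enolate arylation) forms the C3–aryl bond, the bulky biarylphosphine and the ortho-methoxy group of 3 should hold it at monoarylation, and phosphate is too weak a nucleophile to touch the C–F bond or the acetal.

Step 4
Reactants: 6 1-[2-fluoro-4-(tetrahydro-2H-pyran-2-yloxy)phenyl]-2-(7-methoxy-2,2-dimethyl-2H-chromen-6-yl)ethan-1-one
Product: 8 rac-3-(7-methoxy-2,2-dimethyl-2H-chromen-6-yl)-7-(tetrahydro-2H-pyran-2-yloxy)chroman-4-one, via hydroxymethyl ketone 7 (not isolated)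
Conditions: (CH2O)n (1.3 equiv), K2CO3 (2.5 equiv), DMF–H2O (20:1), 60 → 90 °C
Reagents that add atoms: formaldehyde (used as paraformaldehyde), C=O
Why: Carbonate forms the C3 enolate of 6, which adds to formaldehyde (C2–C3 bond) to give 7; the C2 alkoxide of 7 then attacks C8a of ring A, the Meisenheimer adduct is stabilised by the ortho C4 carbonyl, and loss of fluoride gives the O1–C8a bond. The closest known chemistry is the base-mediated hydroxymethylation of deoxybenzoins joined to the SNAr closure of β-hydroxy 2-fluoroaryl ketones to chroman-4-ones (tandem aldol–SNAr annulation). Ring C closes in a 6-exo-trig addition–elimination at the ipso carbon. The new stereocentre C3 is formed without control and is left racemic on purpose, because it is α to C4=O and benzylic and could not survive carbonate; it is set in step 7. The step needs the irreversible SNAr to outrun loss of water from 7 (α-methylene ketone) and a second hydroxymethylation; both side channels are reversible under carbonate in wet DMF (oxa-Michael re-addition, retro-aldol) and drain back into 7, and only a small excess of formaldehyde is used. The THP ether keeps O7 from becoming a phenoxide that would cancel the activation of C8a by C4=O, and with a single C–F bond no regiochemical question arises.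

Step 5
Reactants: 8 rac-3-(7-methoxy-2,2-dimethyl-2H-chromen-6-yl)-7-(tetrahydro-2H-pyran-2-yloxy)chroman-4-one
Product: 9 rac-7-hydroxy-3-(7-methoxy-2,2-dimethyl-2H-chromen-6-yl)chroman-4-one
Conditions: PPTS (0.2 equiv), MeOH, 45 °C
Reagents that add atoms: none
Why: Acid-catalysed transacetalisation to methanol removes the THP group under pyridinium-level acidity that the electron-rich chromene double bond should tolerate, and C3 is still racemic, so enolisation here costs nothing.

Step 6
Reactants: 9 rac-7-hydroxy-3-(7-methoxy-2,2-dimethyl-2H-chromen-6-yl)chroman-4-one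
Product: 10 3-(7-methoxy-2,2-dimethyl-2H-chromen-6-yl)-2H-chromene-4,7-diyl bis(prop-2-en-1-yl) dicarbonate
Conditions: NaHMDS (2.3 equiv), TMEDA, THF, −78 °C; allyl chloroformate (2.5 equiv), −78 → 0 °C
Reagents that add atoms: allyl chloroformate, C=CCOC(=O)Cl
Why: Double O-acylation by a hard chloroformate turns the phenoxide into the aryl allyl carbonate and the TMEDA-solvated sodium enolate into the allyl enol carbonate, which erases C3 as a stereocentre on purpose; any C-acylated β-keto allyl ester formed alongside would enter the same palladium enolate in step 7.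

Step 7
Reactants: 10 3-(7-methoxy-2,2-dimethyl-2H-chromen-6-yl)-2H-chromene-4,7-diyl bis(prop-2-en-1-yl) dicarbonate
Product: 11 (3S)-7-hydroxy-3-(7-methoxy-2,2-dimethyl-2H-chromen-6-yl)-2,3-dihydro-4H-chromen-4-one
Conditions: Pd2(dba)3 (5 mol%), the appropriate enantiomer of t-BuPHOX (12.5 mol%), Meldrum's acid (4 equiv), THF, 20 °C; direct chromatography without base
Reagents that add atoms: none
Why: Palladium-catalysed decarboxylative asymmetric protonation, in which Pd(0)/PHOX ionises both allyl carbonates, loss of CO2 gives the phenoxide and a PHOX-bound palladium enolate, and Meldrum's acid protonates C3 on the enolate face left open by the ligand while its anion scavenges both allyl groups, so that C3–H is set as (S) under aprotic, weakly acidic conditions that should not enolise the product.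

## Compound list

1 | 4-bromo-3-methoxyphenol | COc1cc(O)ccc1Br | starting material
2 | 3-methylbut-2-enal (prenal) | CC(C)=CC=O | starting material
3 | 6-bromo-7-methoxy-2,2-dimethyl-2H-chromene | COc1cc2OC(C)(C)C=Cc2cc1Br | intermediate
4 | 1-(2-fluoro-4-hydroxyphenyl)ethan-1-one | CC(=O)c1ccc(O)cc1F | starting material
5 | 1-[2-fluoro-4-(tetrahydro-2H-pyran-2-yloxy)phenyl]ethan-1-one (racemic acetal) | CC(=O)c1ccc(OC2CCCCO2)cc1F | intermediate
6 | 1-[2-fluoro-4-(tetrahydro-2H-pyran-2-yloxy)phenyl]-2-(7-methoxy-2,2-dimethyl-2H-chromen-6-yl)ethan-1-one (racemic acetal) | COc1cc2OC(C)(C)C=Cc2cc1CC(=O)c1ccc(OC2CCCCO2)cc1F | intermediate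
7 | 1-[2-fluoro-4-(tetrahydro-2H-pyran-2-yloxy)phenyl]-3-hydroxy-2-(7-methoxy-2,2-dimethyl-2H-chromen-6-yl)propan-1-one (not isolated, stereocentres uncontrolled) | COc1cc2OC(C)(C)C=Cc2cc1C(CO)C(=O)c1ccc(OC2CCCCO2)cc1F | intermediate
8 | rac-3-(7-methoxy-2,2-dimethyl-2H-chromen-6-yl)-7-(tetrahydro-2H-pyran-2-yloxy)chroman-4-one (diastereomer mixture at the acetal carbon) | COc1cc2OC(C)(C)C=Cc2cc1C1COc2cc(OC3CCCCO3)ccc2C1=O | intermediate
9 | rac-7-hydroxy-3-(7-methoxy-2,2-dimethyl-2H-chromen-6-yl)chroman-4-one | COc1cc2OC(C)(C)C=Cc2cc1C1COc2cc(O)ccc2C1=O | intermediate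
10 | 3-(7-methoxy-2,2-dimethyl-2H-chromen-6-yl)-2H-chromene-4,7-diyl bis(prop-2-en-1-yl) dicarbonate (enol allyl carbonate at C4, aryl allyl carbonate at C7) | COc1cc2OC(C)(C)C=Cc2cc1C1=C(OC(=O)OCC=C)c2ccc(OC(=O)OCC=C)cc2OC1 | intermediate
11 | (3S)-7-hydroxy-3-(7-methoxy-2,2-dimethyl-2H-chromen-6-yl)-2,3-dihydro-4H-chromen-4-one | COc1cc2c(cc1[C@H]1COc3cc(O)ccc3C1=O)C=CC(C)(C)O2 | target

## Step count and risks

Total steps: 7. Longest linear sequence: 6 steps (1 → 3 → 6 → 8 → 9 → 10 → 11, or equally 4 → 5 → 6 → …).

Steps most likely to fail: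

Step 4. Loss of water from the aldol adduct to the α-methylene ketone, followed by conjugate addition of a second enolate or polymerisation, may outrun the ring closure; the SNAr itself may be slow because the para acetal oxygen donates into the C4 carbonyl. The fallback sets out from 6 and brings C2 in at the formyl oxidation level, where neither dehydration nor double addition is possible. Condensation of 6 with N,N-dimethylformamide dimethyl acetal (toluene, 100 °C) should give the enaminone F1. Heating F1 with K2CO3 in wet DMF (100–120 °C) should exchange the dimethylamino group for an enolate oxygen, which closes the same O1–C8a bond by SNAr to give the THP-protected isoflavone F2. Conjugate reduction of F2 with L-Selectride (THF, −78 °C, NH4Cl quench) returns to the route at 8.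

Step 7. The phenol released in the same flask may compete with Meldrum's acid as an achiral proton donor and erode the facial selectivity, C3-allylation may intrude if protonation is slow, and the sense of induction has to be found by trial. The fallback sets out from 9 and replaces enolate protonation by a dynamic kinetic reduction. Silylation (TBSCl, imidazole, DMF) should give the silyl ether F3. Asymmetric transfer hydrogenation with RuCl[(S,S)-TsDPEN](p-cymene) in HCO2H/Et3N (5:2, 40 °C), during which C3 epimerises under the amine while hydride is delivered to one face of C4=O, is expected to give the cis-(3S,4S)-alcohol F4. Dess–Martin periodinane (NaHCO3, CH2Cl2, 0 °C) should return the C4 ketone without touching C3, giving the silyl-protected (S)-ketone F5. HF·pyridine in THF at 0 °C removes the silyl group under acidic, aprotic conditions and arrives at 11.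

Step 1. Poor regiocontrol (attack at C2 between OH and OMe) or oligomerisation of prenal may leave the bromophenol largely unconverted. The fallback sets out from 1 and builds ring D by a sigmatropic route. O-Alkylation with 3-chloro-3-methylbut-1-yne (K2CO3, KI, cat. CuI, acetone, reflux) should give the propargyl ether F6. Heating F6 in N,N-diethylaniline at 180 °C (aromatic propargyl Claisen rearrangement, 1,5-hydrogen shift, oxa-6π closure) comes back to the route at 3.

## Further compounds

F1 | step 4 | 3-(dimethylamino)-1-[2-fluoro-4-(tetrahydro-2H-pyran-2-yloxy)phenyl]-2-(7-methoxy-2,2-dimethyl-2H-chromen-6-yl)prop-2-en-1-one | CN(C)C=C(C(=O)c1ccc(OC2CCCCO2)cc1F)c1cc2C=CC(C)(C)Oc2cc1OC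
F2 | step 4 | 3-(7-methoxy-2,2-dimethyl-2H-chromen-6-yl)-7-(tetrahydro-2H-pyran-2-yloxy)-4H-chromen-4-one | COc1cc2OC(C)(C)C=Cc2cc1C1=COc2cc(OC3CCCCO3)ccc2C1=O
F3 | step 7 | rac-7-[(tert-butyldimethylsilyl)oxy]-3-(7-methoxy-2,2-dimethyl-2H-chromen-6-yl)chroman-4-one | COc1cc2OC(C)(C)C=Cc2cc1C1COc2cc(O[Si](C)(C)C(C)(C)C)ccc2C1=O
F4 | step 7 | (3S,4S)-7-[(tert-butyldimethylsilyl)oxy]-3-(7-methoxy-2,2-dimethyl-2H-chromen-6-yl)chroman-4-ol | COc1cc2c(cc1[C@H]1COc3cc(O[Si](C)(C)C(C)(C)C)ccc3[C@H]1O)C=CC(C)(C)O2
F5 | step 7 | (3S)-7-[(tert-butyldimethylsilyl)oxy]-3-(7-methoxy-2,2-dimethyl-2H-chromen-6-yl)chroman-4-one | COc1cc2c(cc1[C@H]1COc3cc(O[Si](C)(C)C(C)(C)C)ccc3C1=O)C=CC(C)(C)O2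
F6 | step 1 | 1-bromo-2-methoxy-4-[(2-methylbut-3-yn-2-yl)oxy]benzene | COc1cc(OC(C)(C)C#C)ccc1Br
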